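The rate constants come from no measurement; no experiment stands behind them.

Time is what you should watch here. South, north and south-east each get 30 min, but each vessel hands that time to a molecule differently.

all flasks: Z 10 mol%; Q 11 mM
- south: J 0.48 M; a single well-mixed tank run continuously and read at steady state, 30 min in it on average
- north: J 0.48 M (fed, over 30.0 min); all but J at the start; J goes in evenly over 30.0 min, the run ends at 30 min; time 30 min
- south-east: J 0.48 M; everything together in a closed stirred flask, run for 30 min; time 30 min

    J + Z ⇌ X + Z, rate k1*[J]*[Z] forward; the back reaction follows from the equilibrium constant (K1 = 4.0, k1 = 0.075 M⁻¹ s⁻¹)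
    X ⇌ E (K2 = 0.33, k2 = 1.3 × 10⁻⁴ s⁻¹)
    E ⇌ J (k3 = 2.3 × 10⁻⁴ s⁻¹)
    Z + Q → Z.Q (k4 = 0.89 M⁻¹ s⁻¹)

- the stated concentrations are those of everything mixed, before any reaction; amounts are the same in each set-up
- the feed brings no volume worth counting
- run time (north): 30 min

- the set-up with the highest amount of X at the outlet or at the end, in percent of the J put in ("none" if the first two lie within 2 percentage points) (south / north / south-east / none)
- amount of X at the outlet or at the end, in percent of the J put in, south
- amount of X at the outlet or at the end, in percent of the J put in, north
- amount of X at the outlet or at the end, in percent of the J put in, south-east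

First count the working catalyst. Per Q, binding to Z runs at 2.56 min⁻¹, faster than J turns at 0.216 min⁻¹, and Q is charged below Z. So reckon with 0.0370 M of Z.

Now follow one molecule. It swings between J and X at a pace λ of 0.208 min⁻¹, both ways summed, and it is X for 80.0% of the time. Call N = λ times the time, the Damköhler number of the pair: 6.24.

The pair feeds E at 0.00988 min⁻¹, slower than λ, and E leaves at 0.0374 min⁻¹. E therefore heads for 20.9%, and its own number is 1.42.

The late share is the part of a change not yet made at the reading. In the closed flask it is the exponential of minus the number. In the tank a molecule stands at a fork, turn or leave, so it is one over one plus the number. In the fed flask it is the closed value averaged over the ages of the molecules.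

| set-up | J to X, late | E, late |
|---|---|---|
| south | 13.8% | 41.3% |
| north | 16.0% | 53.4% |
| south-east | 0.194% | 24.2% |

Read the first column: south-east is far less late than the other two. Read the second: south-east should also hold the most E, with the smallest late share. X is the pair's share of what is neither E nor late, so I expect 59.2% in south, 59.4% in north and 67.2% in south-east. The best is south-east.

The forecast gave 59%, 58% and 66%, with south-east best: “the closed flask wins clearly”. Its south-east figure lies below mine.

The simulation gives 59.1% in south, 59.2% in north and 66.6% in south-east, so south-east is best. In south-east, by 15.0 min, Q stood at 0% of its charge and X at 67.5%, with E at 12.7%; at 30.0 min E held 16.9%. North ended with 29.3% of J, against 16.5% in south-east, on a reckoned late share of 16.0% against 0.194%. A neighbour of south-east with 0.19 M of J and 0.0579 equiv of Q has 0.00800 M of working Z, so N falls to 1.35 and its reckoned late share rises to 25.9%. That flask ended with 52.6% of X and 27% of J.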